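Blue, grey and violet are charged alike in substrate, 0.200 M, and partner, 0.240 M, which makes substrate the limiting reagent, and they part in free catalyst.

common to all: substrate 0.200 M; partner 0.240 M
- blue: free catalyst 0.00400 M
- grey: free catalyst 0.00200 M
- violet: free catalyst 8.70 × 10⁻⁴ M; time 14 min

| blue run: time / min | blue run: [product] / M | grey run: time / min | grey run: [product] / M |
|---|---|---|---|
| 0.56 | 0.0215 | 0.56 | 0.0096 |
| 1.1 | 0.0370 | 1.1 | 0.0179 |
| 2.0 | 0.0561 | 2.0 | 0.0283 |
| 3.9 | 0.0817 | 3.9 | 0.0479 |
| 7.4 | 0.1045 | 7.4 | 0.0694 |
| 14 | 0.1251 | 14 | 0.0941 |

(standard deviation of a reading: 6 × 10⁻⁴ M)

- Overall: substrate + partner -> product, with free catalyst as catalyst.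
- Constant volume, constant temperature.
- What is held in complexes is read along with the free species.
- "The second partner" is partner.
- An order is taken over about fifteen percent of the charge, up and down.

- apparent order in [free catalyst] of the starting rate, round the charge of the blue run (the rate where two percent of its substrate have turned into product)
- product in the violet run at 14 min, as a share of the substrate charged

We set the blue and grey runs side by side at equal product, with straight chords between neighbouring readings. The grey reading at 3.9 min is matched on the blue chord at 1.61 min, a stretch of 2.42, and the blue reading at 2.0 min on the grey chord at 5.23 min, a stretch of 2.62. The curves bend, so the two chords err in opposite directions, and we take the mean, 2.52, which is more than the ratio of the charges, 2.00. Suppose a fixed amount of each charge does no work and the clock follows the remainder. The two runs then fold into one number, the dead share, the fraction of the blue charge that does no work: 0.170, which is 6.82 × 10⁻⁴ M.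

A rate proportional to the remainder has the order one over (one minus the dead share) at the blue charge, so we expect 1.21. Violet keeps 1.88 × 10⁻⁴ M against 0.00132 M in grey, so its 14 min count as 2.00 min of grey. A straight line between the grey readings at 1.1 min and 2.0 min gives 0.0283 M, or 14.1% of the violet substrate.

Was one number enough? Further up, the grey reading at 7.4 min and the blue reading at 3.9 min give stretches of 2.48 and 2.74, with the mean 2.61. Put back in, this gives 7.57 × 10⁻⁴ M and a grey-equivalent time of 1.27 min, so violet moves to 9.96%. The first violet remainder is 21.6% of the violet charge, a small difference between two near amounts, so we commit to the mean of the two estimates, 12.0%.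

The forecast gave 1.27 and 20%, its author saying "lean between these, toward the titration".

The flask gives an order of 1.2 and 12.9% for violet.

    free catalyst + substrate ⇌ catalyst-substrate complex, settled at all times (1.440 M⁻¹)
    catalyst-substrate complex + partner → product + free catalyst (253.8 M⁻¹ min⁻¹)
    free catalyst + impurity → spent catalyst
    2 free catalyst → 2 spent catalyst (55.68 M⁻¹ min⁻¹)

Fitted with the main steps alone, the readings leave a residual of 13 in units of the scatter. The dead share makes the blue remainder 17.6 times the violet one, so the 14 min of violet count as 0.794 min of blue. Violet made 0.0257 M, and the blue run read 0.0215 M at 0.56 min and 0.0370 M at 1.1 min.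

The numbers in the tables are calculated with made-up constants; scatter was added.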